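I had 0.0800 M of J and 4.00 × 10⁻⁴ M of E for the south flask, with 0.290 M of G proposed, and I had to decide whether that charge was worth running for 47 min.

| flask | J | G | E | time |
|---|---|---|---|---|
| north-west | 0.0800 M | 0.120 M | 4.00 × 10⁻⁴ M |  |
| west | 0.0320 M | 0.0720 M | 4.00 × 10⁻⁴ M |  |
| north-east | 0.0800 M | 0.180 M | 4.00 × 10⁻⁴ M |  |
| south | 0.0800 M | 0.290 M | 4.00 × 10⁻⁴ M | 47 min |

- north-west run (time / min: [Q] / M): 5.9: 0.0206; 12: 0.0325; 18: 0.0429; 24: 0.0510; 29: 0.0545; 35: 0.0618; 41: 0.0643; 47: 0.0691
- west run (time / min: [Q] / M): 5.9: 0.0127; 12: 0.0215; 18: 0.0259; 24: 0.0286; 29: 0.0307; 35: 0.0310; 41: 0.0313; 47: 0.0323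
- north-east run (time / min: [Q] / M): 5.9: 0.0206; 12: 0.0336; 18: 0.0441; 24: 0.0513; 29: 0.0553; 35: 0.0601; 41: 0.0656; 47: 0.0700

(scatter of a reading: 6 × 10⁻⁴ M)

- Overall: J + G -> Q, with E as catalyst.
- Constant volume, constant temperature.
- Bound and free are read together.
- "The second partner" is G.
- An order is taken over about fifteen percent of the charge, up and down.

* reaction order in [J] at the outset, round the charge of the north-west run, defined at two percent of the J turned into Q (one fixed amount of Q, the same in the runs compared)
* reaction order in [G] at the outset, round the charge of the north-west run, defined at two percent of the J turned into Q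
* the west run starts with 0.0480 M less of J and of G than the north-west run, and with no Q. Compared where both hold the same amount of J, once fifteen percent of what the west run was charged with has turned into Q, is the west run faster, slower or alike (within a tenth)?
* Q in the south run at 47 min, as a share of the J charged

J is the limiting reagent of the south charge, with less of it than of G, so I followed the fraction of J left and not the Q made. I defined the left-fraction constant of a run as the logarithm of J charged over J left, divided by the time. At the last reading it came to 0.0424 min⁻¹ in the north-west run and 0.0442 min⁻¹ in the north-east run.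

The north-east run then held 0.0100 M of J, so a scatter of 6 × 10⁻⁴ M in that reading moved its constant by 0.00128 min⁻¹. The gap between the two runs, 0.00183 min⁻¹, was smaller than two such steps, so I read no effect of G from it.

At 12 min the north-west run gave 0.0434 min⁻¹, and the west run, charged with 0.0320 M of J, gave 0.0929 min⁻¹ at the same time, twice that reading. I therefore expected the west run to be faster than the north-west run in the comparison asked, and I took the constant to belong to one charge of J. I left J and E unchanged and changed G. For the south run I carried the mean of the north-west and north-east constants, the carried left-fraction constant 0.0433 min⁻¹. Over 47 min it leaves 13.1% of the J, which makes Q 86.9% of the J charged.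

The forecast gave orders of 0.2 in J and 0.03 in G, called the west run faster, and put the south run at 87%, which matches my figure at this rounding. On G it said: “Mild inhibition by excess G cannot be excluded”.

    E + J → Lx + Z (1446 M⁻¹ min⁻¹)
    Lx + G → Q + E (906.0 M⁻¹ min⁻¹)
    2 J ⇌ J2, settled at all times (337.0 M⁻¹)
    E + Z ⇌ EZ, settled at all times (38.60 M⁻¹)

The flask gave orders of 0.48 in J and 0.12 in G, the west run faster, and 86.8% in the south run, whose constant of 0.0431 min⁻¹ stands beside the carried 0.0433 min⁻¹. While J was there, E + J → Lx + Z and Lx + G → Q + E ran in turn, each turn adding one Z, and at half of the charge turned, the constant read 0.0440 min⁻¹ in the north-west run and 0.0890 min⁻¹ in the west run, twice the north-west value. With Z about equal to the Q made at that point, [EZ]/[E] stood at 0.618 in the west run and 1.54 in the north-west run.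

(The data come from a simulation with constants of no real substance; the scatter is artificial.)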